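**Retrosynthetic overview**
- The dienyl side chain is cut at C15=C16: aldol addition/elimination between a cyclopentyl acetic ester and a C11 trienal made by Heck coupling.
- The cyclopentane is cut at C26–C14: SmI2 ketyl–olefin cyclisation of an aldehyde/enoate, steered by the C10 hydroxyl.
- The spiro carbon C11 is cut at C11–C12: Wittig olefination to an allyl enol ether, then Claisen ([3,3]) rearrangement (key step).
- The cyclohexane is bought as (S)-(+)-carvone. Its stereocentre sets C6 (alkylation) and C10 (epoxidation, later hydride opening), then is sacrificed when isopropenyl becomes the tetrasubstituted enal.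
- Ring order: cyclohexane (ring A, from the pool), then cyclopentane (ring B, radical cyclisation).

Assumption and labels: allyl chloromethyl ether and tert-butyl(3-iodopropoxy)dimethylsilane are taken as catalogue reagents; labels are C6–C11 for the cyclohexane (C6 propyl chain C5–C3, C7 enal unit C2/C1, C10 methyl carbinol, C11 spiro), C12/C13/C14/C26 for the cyclopentane, C15 onward for the side chain, C27 for its CH2OH.

**Step 1**
Reactants: 1 (S)-(+)-carvone; 2 tert-butyl(3-iodopropoxy)dimethylsilane
Product: 3 trans-6-alkylcarvone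
Conditions: LiN(iPr)2, THF, −78 °C; then 2, DMPU, −78 → −20 °C
Reagents that add atoms: none
Why: Kinetic deprotonation gives the cross-conjugated lithium dienolate, and its SN2 enolate alkylation at C6 occurs on the face opposite the neighbouring isopropenyl group, so the new C6 stereocentre is trans to the carvone stereocentre.

**Step 2**
Reactants: 3 trans-6-alkylcarvone
Product: 4 epoxy ketone
Conditions: H2O2 (30 % aq.), NaOH, MeOH, 0 °C
Reagents that add atoms: hydrogen peroxide, OO
Why: In this Weitz–Scheffer nucleophilic epoxidation hydroperoxide adds axially to the enone β-carbon anti to the isopropenyl group, so the oxirane (the future C10–O bond) is trans to isopropenyl and cis to the C6 chain, as with carvone itself.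

**Step 3**
Reactants: 5 allyl chloromethyl ether; 6 triphenylphosphine
Product: 7 (allyloxymethyl)triphenylphosphonium chloride
Conditions: toluene, 25 → 60 °C
Reagents that add atoms: none
Why: SN2 quaternisation of the phosphine by the reactive α-chloro ether gives the Wittig salt, with no stereocentre involved.

**Step 4**
Reactants: 4 epoxy ketone; 7 (allyloxymethyl)triphenylphosphonium chloride
Product: 9 quaternary epoxy aldehyde, via allyl enol ether 8 (not isolated)
Conditions: 7, KN(SiMe3)2, THF, −78 → 0 °C; add 4, 0 → 25 °C; filter through basic Al2O3; xylene, 140 °C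
Reagents that add atoms: none
Why: Wittig olefination gives the allyl enol ether, whose thermal Claisen ([3,3]-sigmatropic) rearrangement through a chair transition state forms the C11–C12 bond on the ring face opposite both the C6 chain and the oxirane oxygen, setting the quaternary C11 with the formyl group cis to the C6 chain.

**Step 5**
Reactants: 9 quaternary epoxy aldehyde
Product: 10 allyl diol
Conditions: LiAlH4, THF, 0 → 50 °C
Reagents that add atoms: none
Why: Hydride reduces the aldehyde and opens the trisubstituted epoxide by SN2 attack at the less substituted C9 (trans-diaxial opening), so the C10–O bond and the tertiary carbinol configuration are untouched.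

**Step 6**
Reactants: 10 allyl diol
Product: 11 triol
Conditions: Sia2BH (from BH3·THF and 2-methylbut-2-ene), THF, 0 °C; then NaOH, H2O2, 0 → 25 °C
Reagents that add atoms: hydrogen peroxide, OO
Why: Anti-Markovnikov hydroboration–oxidation with the bulky disiamylborane picks the monosubstituted allyl alkene over the ring-bound 1,1-disubstituted isopropenyl group, and no stereocentre is formed.

**Step 7**
Reactants: 11 triol
Product: 12 hydroxy dialdehyde
Conditions: Dess–Martin periodinane, CH2Cl2, 0 → 25 °C
Reagents that add atoms: none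
Why: Dess–Martin oxidation converts both primary alcohols into aldehydes and cannot oxidise the tertiary alcohol, so no stereocentre is affected.

**Step 8**
Reactants: 12 hydroxy dialdehyde; 13 ethyl (triphenylphosphoranylidene)acetate
Product: 14 aldehyde enoate
Conditions: CH2Cl2, 25 °C
Reagents that add atoms: none
Why: Wittig olefination with a stabilised ylide is E-selective and takes only the unhindered aldehyde (released from its lactol with the C10 hydroxyl), not the neopentyl aldehyde on the quaternary carbon.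

**Step 9**
Reactants: 14 aldehyde enoate
Product: 15 spiro cyclopentanol ester
Conditions: SmI2 (2.5 equiv), MeOH, THF, −78 °C
Reagents that add atoms: none
Why: In this SmI2 ketyl–olefin radical cyclisation (5-exo-trig) the samarium ketyl is held by chelation to the cis C10 hydroxyl, which puts the C26 oxygen on the C10 side, and the ester chain lies anti to the bulky O–Sm group, giving the trans-2-substituted cyclopentanol at C14.

**Step 10**
Reactants: 15 spiro cyclopentanol ester
Product: 16 α-methylene aldehyde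
Conditions: SeO2, pyridine (cat.), 1,4-dioxane, 80 °C
Reagents that add atoms: selenium dioxide, O=[Se]=O
Why: Riley allylic oxidation (ene reaction then [2,3]-sigmatropic shift) of the only alkene takes its methyl group through to the 2-substituted acrolein and leaves the ring stereocentres alone.

**Step 11**
Reactants: 16 α-methylene aldehyde
Product: 17 tetrasubstituted (Z)-enal
Conditions: RuHCl(CO)(PPh3)3 (5 mol %), toluene, 80 °C
Reagents that add atoms: none
Why: Ruthenium hydride addition/β-hydride elimination (alkene isomerisation) moves the double bond into conjugation at the tetrasubstituted position and removes the spent carvone stereocentre; geometry is thermodynamic, with methyl next to the unsubstituted C8 and the smaller formyl next to the branched C6, so only moderate selectivity (roughly 3:1) is expected and the minor isomer is separated and re-equilibrated.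

**Step 12**
Reactants: 17 tetrasubstituted (Z)-enal
Product: 18 dioxolane acetal
Conditions: (Me3SiOCH2)2, Me3SiOTf (cat.), CH2Cl2, −78 °C; then pyridine, aq. NaHCO3
Reagents that add atoms: 1,2-bis(trimethylsilyloxy)ethane, C[Si](C)(C)OCCO[Si](C)(C)C
Why: Noyori acetalisation at low temperature masks the enal as its dioxolane under kinetic conditions without moving or isomerising the tetrasubstituted double bond.

**Step 13**
Reactants: 19 6-methylhept-5-en-2-one
Product: 20 enol triflate
Conditions: KN(SiMe3)2, THF, −78 °C; then PhNTf2, −78 → 0 °C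
Reagents that add atoms: N-phenylbis(trifluoromethanesulfonimide), O=S(=O)(N(c1ccccc1)S(=O)(=O)C(F)(F)F)C(F)(F)F
Why: Kinetic enolisation of the methyl ketone on the methyl side followed by O-triflation gives the terminal enol triflate.

**Step 14**
Reactants: 20 enol triflate; 21 acrolein
Product: 22 trienal
Conditions: Pd(OAc)2 (5 mol %), PPh3, Et3N, DMF, 60 °C
Reagents that add atoms: none
Why: In this Mizoroki–Heck coupling syn-carbopalladation of acrolein and syn β-hydride elimination give the (E)-enal and leave the 1,1-disubstituted alkene in place.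

**Step 15**
Reactants: 18 dioxolane acetal; 22 trienal
Product: 23 aldol adduct
Conditions: LiN(iPr)2 (3.3 equiv), THF, −78 °C; then 22, −78 °C
Reagents that add atoms: none
Why: After both hydroxyls are deprotonated the lithium ester enolate undergoes aldol addition (1,2) to the enal carbonyl, and the two new stereocentres (mixtures) are removed in the next step.

**Step 16**
Reactants: 23 aldol adduct
Product: 25 trienoate acetate, via bis-acetate 24 (not isolated)
Conditions: Ac2O, Et3N, DMAP, CH2Cl2, 0 → 25 °C; then DBU, 25 °C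
Reagents that add atoms: acetic anhydride, CC(=O)OC(C)=O
Why: Acetylation followed by DBU-induced E1cB elimination gives the thermodynamically preferred (E)-2-alkylidene ester, with the ester trans to the dienyl chain, from both aldol diastereomers.

**Step 17**
Reactants: 25 trienoate acetate
Product: 26 protected trienol
Conditions: iBu2AlH (excess), CH2Cl2, −78 °C; Rochelle salt work-up
Reagents that add atoms: none
Why: 1,2-Hydride reduction with diisobutylaluminium hydride turns the conjugated ester into the allylic alcohol and cleaves the acetate without touching the acetal, the silyl ether or any alkene.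

**Step 18**
Reactants: 26 protected trienol
Product: 28 CNP0246965.1, via desilylated acetal 27 (not isolated)
Conditions: Bu4NF, THF, 0 → 25 °C; then pyridinium p-toluenesulfonate, acetone–H2O, 25 °C
Reagents that add atoms: water, O
Why: Fluoride-induced desilylation and mild acid-catalysed acetal hydrolysis unmask the primary alcohol and the enal, with no stereocentre or double bond involved.

**Compound list**

1 | (S)-(+)-carvone, (5S)-2-methyl-5-(prop-1-en-2-yl)cyclohex-2-en-1-one | CC1=CC[C@@H](CC1=O)C(C)=C | starting material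
2 | tert-butyl(3-iodopropoxy)dimethylsilane | CC(C)(C)[Si](C)(C)OCCCI | starting material
3 | (5S,6R)-6-[3-(tert-butyldimethylsilyloxy)propyl]-2-methyl-5-(prop-1-en-2-yl)cyclohex-2-en-1-one (chain trans to isopropenyl) | O=C1[C@H](CCCO[Si](C)(C)C(C)(C)C)[C@@H](C(C)=C)CC=C1C | intermediate
4 | (1S,3R,4S,6S)-3-[3-(tert-butyldimethylsilyloxy)propyl]-1-methyl-4-(prop-1-en-2-yl)-7-oxabicyclo[4.1.0]heptan-2-one (oxirane trans to isopropenyl, cis to the chain) | O=C1[C@H](CCCO[Si](C)(C)C(C)(C)C)[C@@H](C(C)=C)C[C@@H]2O[C@]12C | intermediate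
5 | allyl chloromethyl ether, 3-(chloromethoxy)prop-1-ene | C=CCOCCl | starting material
6 | triphenylphosphine | c1ccc(cc1)P(c1ccccc1)c1ccccc1 | starting material
7 | (allyloxymethyl)triphenylphosphonium chloride | C=CCOC[P+](c1ccccc1)(c1ccccc1)c1ccccc1.[Cl-] | intermediate
8 | allyl enol ether of 4 (C=O replaced by C=CH–O–allyl, E/Z mixture) | C=CCOC=C1[C@H](CCCO[Si](C)(C)C(C)(C)C)[C@@H](C(C)=C)C[C@@H]2O[C@]12C | intermediate
9 | (1R,2R,3R,4S,6S)-2-allyl-3-[3-(tert-butyldimethylsilyloxy)propyl]-1-methyl-4-(prop-1-en-2-yl)-7-oxabicyclo[4.1.0]heptane-2-carbaldehyde (CHO cis to the chain and to the oxirane oxygen) | C=CC[C@@]1(C=O)[C@H](CCCO[Si](C)(C)C(C)(C)C)[C@@H](C(C)=C)C[C@@H]2O[C@]12C | intermediate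
10 | (1S,2S,3R,4S)-2-allyl-2-(hydroxymethyl)-1-methyl-3-[3-(tert-butyldimethylsilyloxy)propyl]-4-(prop-1-en-2-yl)cyclohexan-1-ol | C=CC[C@@]1(CO)[C@H](CCCO[Si](C)(C)C(C)(C)C)[C@@H](C(C)=C)CC[C@]1(C)O | intermediate
11 | (1S,2S,3R,4S)-2-(hydroxymethyl)-2-(3-hydroxypropyl)-1-methyl-3-[3-(tert-butyldimethylsilyloxy)propyl]-4-(prop-1-en-2-yl)cyclohexan-1-ol | OCCC[C@@]1(CO)[C@H](CCCO[Si](C)(C)C(C)(C)C)[C@@H](C(C)=C)CC[C@]1(C)O | intermediate
12 | (1R,2S,5S,6R)-2-hydroxy-2-methyl-1-(3-oxopropyl)-6-[3-(tert-butyldimethylsilyloxy)propyl]-5-(prop-1-en-2-yl)cyclohexane-1-carbaldehyde (in equilibrium with its six-membered lactol) | O=CCC[C@@]1(C=O)[C@H](CCCO[Si](C)(C)C(C)(C)C)[C@@H](C(C)=C)CC[C@]1(C)O | intermediate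
13 | ethyl (triphenylphosphoranylidene)acetate | CCOC(=O)C=P(c1ccccc1)(c1ccccc1)c1ccccc1 | starting material
14 | ethyl (2E)-5-[(1R,2S,5S,6R)-1-formyl-2-hydroxy-2-methyl-6-[3-(tert-butyldimethylsilyloxy)propyl]-5-(prop-1-en-2-yl)cyclohexyl]pent-2-enoate | CCOC(=O)/C=C/CC[C@@]1(C=O)[C@H](CCCO[Si](C)(C)C(C)(C)C)[C@@H](C(C)=C)CC[C@]1(C)O | intermediate
15 | ethyl 2-[(1S,2S,5S,6S,9S,10R)-1,6-dihydroxy-6-methyl-9-(prop-1-en-2-yl)-10-[3-(tert-butyldimethylsilyloxy)propyl]spiro[4.5]decan-2-yl]acetate (C26–OH trans to the C14 chain, cis to C10) | CCOC(=O)C[C@@H]1CC[C@]2([C@H](CCCO[Si](C)(C)C(C)(C)C)[C@@H](C(C)=C)CC[C@]2(C)O)[C@H]1O | intermediate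
16 | as 15 with 9-(3-oxoprop-1-en-2-yl) in place of isopropenyl (2-substituted acrolein) | CCOC(=O)C[C@@H]1CC[C@]2([C@H](CCCO[Si](C)(C)C(C)(C)C)[C@@H](C(=C)C=O)CC[C@]2(C)O)[C@H]1O | intermediate
17 | ethyl 2-[(1S,2S,5S,6S,9Z,10R)-1,6-dihydroxy-6-methyl-9-(1-oxopropan-2-ylidene)-10-[3-(tert-butyldimethylsilyloxy)propyl]spiro[4.5]decan-2-yl]acetate (CHO cis to C6) | CCOC(=O)C[C@@H]1CC[C@]2([C@H](CCCO[Si](C)(C)C(C)(C)C)/C(=C(/C)C=O)CC[C@]2(C)O)[C@H]1O | intermediate
18 | 1,3-dioxolane acetal of 17 (9-[1-(1,3-dioxolan-2-yl)ethylidene], Z) | CCOC(=O)C[C@@H]1CC[C@]2([C@H](CCCO[Si](C)(C)C(C)(C)C)/C(=C(/C)C3OCCO3)CC[C@]2(C)O)[C@H]1O | intermediate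
19 | 6-methylhept-5-en-2-one | CC(=O)CCC=C(C)C | starting material
20 | 6-methylhepta-1,5-dien-2-yl trifluoromethanesulfonate | C=C(CCC=C(C)C)OS(=O)(=O)C(F)(F)F | intermediate
21 | acrolein, prop-2-enal | C=CC=O | starting material
22 | (2E)-8-methyl-4-methylidenenona-2,7-dienal | O=C/C=C/C(=C)CCC=C(C)C | intermediate
23 | ethyl (4E)-3-hydroxy-10-methyl-6-methylidene-2-[spirodecanyl core of 18]undeca-4,9-dienoate (mixture at C15 and C16) | C=C(/C=C/C(O)C(C(=O)OCC)[C@@H]1CC[C@]2([C@H](CCCO[Si](C)(C)C(C)(C)C)/C(=C(/C)C3OCCO3)CC[C@]2(C)O)[C@H]1O)CCC=C(C)C | intermediate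
24 | bis-acetate of 23 (acetates on the C16 hydroxyl and the C26 hydroxyl) | C=C(/C=C/C(OC(C)=O)C(C(=O)OCC)[C@@H]1CC[C@]2([C@H](CCCO[Si](C)(C)C(C)(C)C)/C(=C(/C)C3OCCO3)CC[C@]2(C)O)[C@H]1OC(C)=O)CCC=C(C)C | intermediate
25 | ethyl (2E,4E)-10-methyl-6-methylidene-2-[C26-acetoxy spirodecanyl core of 18]undeca-2,4,9-trienoate | C=C(/C=C/C=C(/C(=O)OCC)[C@@H]1CC[C@]2([C@H](CCCO[Si](C)(C)C(C)(C)C)/C(=C(/C)C3OCCO3)CC[C@]2(C)O)[C@H]1OC(C)=O)CCC=C(C)C | intermediate
26 | target with the C3 hydroxyl as tert-butyldimethylsilyl ether and the aldehyde as 1,3-dioxolane | C=C(/C=C/C=C(/CO)[C@@H]1CC[C@]2([C@H](CCCO[Si](C)(C)C(C)(C)C)/C(=C(/C)C3OCCO3)CC[C@]2(C)O)[C@H]1O)CCC=C(C)C | intermediate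
27 | target with the aldehyde as 1,3-dioxolane | C=C(/C=C/C=C(/CO)[C@@H]1CC[C@]2([C@H](CCCO)/C(=C(/C)C3OCCO3)CC[C@]2(C)O)[C@H]1O)CCC=C(C)C | intermediate
28 | CNP0246965.1 (C6 R, C10 S, C11 S, C14 S, C26 S; enal Z; side chain 15E,17E) | C=C(/C=C/C=C(/CO)[C@@H]1CC[C@]2([C@H](CCCO)/C(=C(/C)C=O)CC[C@]2(C)O)[C@H]1O)CCC=C(C)C | target

**Step count**
Total: 18 steps. Longest linear sequence: 15 steps (1, 2, 4–12, 15–18, from (S)-carvone).

**Three steps most likely to fail**

Step 4 (Wittig olefination of a ketone flanked by a quaternary oxirane carbon and a tertiary carbon, then Claisen). The ylide may enolise the ketone or fail to add. The fallback sets out from 4 and comes back at 9. (Allyloxymethyl)diphenylphosphine oxide F1, made from ethyl diphenylphosphinite and 5 by an Arbuzov reaction, is lithiated with LiN(iPr)2 at −78 °C and added to 4 to give the β-hydroxy phosphine oxide F2. This adduct is isolated and then treated with KH in THF, so that a separate Horner–Wittig elimination of diphenylphosphinate gives the same enol ether 8, which is heated in xylene to 9.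

Step 9 (SmI2 cyclisation). The C26 configuration rests on chelation to the C10 hydroxyl, and the wrong C26 epimer or simple aldehyde reduction may compete. The fallback sets out from 12 and comes back at 15. McMurry coupling (TiCl3, Zn(Cu), DME, reflux, high dilution) closes the ring to the spiro cyclopentene F3. VO(acac)2/t-BuOOH, directed by the homoallylic tertiary hydroxyl on C10, gives the syn epoxide F4. LiC≡COEt with BF3·OEt2 opens it at the less hindered C14 with inversion to the trans ynol ether F5, and acid-catalysed hydration (TsOH cat., wet EtOH) gives 15.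

Step 11 (enal geometry). The isomerisation is only thermodynamically biased, and ruthenium hydride re-addition could also erode C6. The fallback sets out from 16 and comes back at 28; it fixes the geometry with a ring instead.
- Pinnick oxidation (NaClO2, NaH2PO4, 2-methylbut-2-ene) gives the acrylic acid F6, and Bu4NF frees the C3 hydroxyl to give the hydroxy acid F7.
- Yamaguchi lactonisation (2,4,6-trichlorobenzoyl chloride, Et3N, then DMAP, toluene, high dilution) gives the eight-membered α-methylene lactone F8.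
- RuHCl(CO)(PPh3)3 moves the double bond into the ring to give the conjugated lactone F9, where the eight-membered ring forces the carbonyl carbon cis to C6.
- F9 is then carried as in steps 15 and 16 through the aldol adduct F10 (with 22), the bis-acetate F11 and the trienoate lactone F12.
- iBu2AlH at −78 °C reduces the ethyl ester and the acetate and takes the lactone to its lactol, which opens on work-up to the hydroxy enal 28.

**Further compounds**

F1 | step 4 | (allyloxymethyl)diphenylphosphine oxide | C=CCOCP(=O)(c1ccccc1)c1ccccc1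
F2 | step 4 | β-hydroxy phosphine oxide adduct of F1 and 4 (mixture at the two new centres) | C=CCOC(P(=O)(c1ccccc1)c1ccccc1)C1(O)[C@H](CCCO[Si](C)(C)C(C)(C)C)[C@@H](C(C)=C)C[C@@H]2O[C@]12C
F3 | step 9 | spiro[4.5]dec-1-ene with C14=C26 double bond, cyclohexane substituents as in 12 | C1=C[C@]2(CC1)[C@H](CCCO[Si](C)(C)C(C)(C)C)[C@@H](C(C)=C)CC[C@]2(C)O
F4 | step 9 | C14–C26 epoxide of F3, oxygen on the face of C10 | C1C[C@]2([C@H](CCCO[Si](C)(C)C(C)(C)C)[C@@H](C(C)=C)CC[C@]2(C)O)[C@H]3O[C@H]31
F5 | step 9 | trans-2-(ethoxyethynyl)cyclopentanol (ynol ether analogue of 15) | CCOC#C[C@@H]1CC[C@]2([C@H](CCCO[Si](C)(C)C(C)(C)C)[C@@H](C(C)=C)CC[C@]2(C)O)[C@H]1O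
F6 | step 11 | 2-substituted acrylic acid from 16 | CCOC(=O)C[C@@H]1CC[C@]2([C@H](CCCO[Si](C)(C)C(C)(C)C)[C@@H](C(=C)C(=O)O)CC[C@]2(C)O)[C@H]1O
F7 | step 11 | hydroxy acid (C3–OH free) | CCOC(=O)C[C@@H]1CC[C@]2([C@H](CCCO)[C@@H](C(=C)C(=O)O)CC[C@]2(C)O)[C@H]1O
F8 | step 11 | eight-membered α-methylene lactone (C3–O–C1) | CCOC(=O)C[C@@H]1CC[C@]2([C@@H]3CCCOC(=O)C(=C)[C@H]3CC[C@]2(C)O)[C@H]1O
F9 | step 11 | conjugated eight-membered lactone, ring C7=C2 double bond (Z) | CCOC(=O)C[C@@H]1CC[C@]2([C@@H]3CCCOC(=O)/C(C)=C3/CC[C@]2(C)O)[C@H]1O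
F10 | step 11 | aldol adduct of F9 and 22 | C=C(/C=C/C(O)C(C(=O)OCC)[C@@H]1CC[C@]2([C@@H]3CCCOC(=O)/C(C)=C3/CC[C@]2(C)O)[C@H]1O)CCC=C(C)C
F11 | step 11 | bis-acetate of F10 | C=C(/C=C/C(OC(C)=O)C(C(=O)OCC)[C@@H]1CC[C@]2([C@@H]3CCCOC(=O)/C(C)=C3/CC[C@]2(C)O)[C@H]1OC(C)=O)CCC=C(C)C
F12 | step 11 | trienoate lactone with C26 acetate | C=C(/C=C/C=C(/C(=O)OCC)[C@@H]1CC[C@]2([C@@H]3CCCOC(=O)/C(C)=C3/CC[C@]2(C)O)[C@H]1OC(C)=O)CCC=C(C)C
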